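**Plan**
- Retrosynthesis cuts the cyclohexene at C5–C6 (CH2–CHPh) and C2–C3 (CH(prenyl)–C(Me)=) together. This is a [3+3] union of a C6–C1–C2 2-aroylallyl 1,3-bis-electrophile with a C3–C4–C5 but-2-ene-1,3-diyl dinucleophile, 1,3-bis(trimethylsilyl)but-2-ene, which leaves the C3=C4 alkene in place with no later adjustment.
- Enabling feature: ring carbon C1 carries the aroyl group and is flanked by two β-carbons (C2, C6), and the aryl ketone has an ortho-hydroxyl (benzofuran 6-OH). Tying that OH to C6 gives a flavanone (temporary pyranone ring). Its 3-alkylidene derivative offers C2 as the only acceptor at first and releases C6 as a chalcone-type acceptor, by E1cB loss of the phenoxide, only after the first C–C bond exists.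
- Forward order of rings: furan ring on the acetophenone (steps 1–2), pyranone ring (3), phenyl on C6 (4), alkylidene (5–8), bis-silane (9–10). Step 11 opens the pyranone, closes the cyclohexene and gives the target itself.
- Stereochemistry: the flavanone C2 (= C6) is set by ligand-controlled conjugate arylation. It directs the first allylsilane addition (C2, anti to the axial phenyl), is then erased, and is re-created trans to the prenyl group in the ring closure. C1 comes from protonation of the enolate anti to the pseudo-axial prenyl group.

Key step: step 11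

Remark (assumption): 1, 2, 5, 8, 11, 16 (as E/Z mixture) and (S)-t-BuPyOx are taken as commercial; cyclohexene carbons are called C1 (aroyl), C2 (prenyl), C3 (methyl), C4, C5, C6 (phenyl).

Step 1
Reactants: 1 1-(2,6-dihydroxy-4-methoxyphenyl)ethan-1-one; 2 2-bromo-1,1-diethoxyethane
Product: 3 1-[2-(2,2-diethoxyethoxy)-6-hydroxy-4-methoxyphenyl]ethan-1-one
Conditions: K2CO3, NaI (cat.), DMF, 100 °C
Reagents that add atoms: none
Why: Williamson etherification; the two phenols are equivalent and, once one is alkylated, the other stays locked in a hydrogen bond to the ketone, so mono-alkylation is expected.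

Step 2
Reactants: 3 1-[2-(2,2-diethoxyethoxy)-6-hydroxy-4-methoxyphenyl]ethan-1-one
Product: 4 1-(6-hydroxy-4-methoxy-1-benzofuran-7-yl)ethan-1-one
Conditions: polystyrenesulfonic acid resin (Amberlyst 15), PhCl, 120 °C
Reagents that add atoms: none
Why: Acid-catalysed cyclodehydration of an aryloxyacetaldehyde acetal (intramolecular Friedel–Crafts alkylation, then loss of ethanol); the oxocarbenium ion can only attack the free position ortho to the ether oxygen, which is activated by the flanking methoxy and the para hydroxyl group.

Step 3
Reactants: 4 1-(6-hydroxy-4-methoxy-1-benzofuran-7-yl)ethan-1-one; 5 N,N-dimethylformamide dimethyl acetal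
Product: 7 furochromone (4H-chromen-4-one fused across benzofuran C6–C7 of 4: pyranone oxygen on C6 and carbonyl carbon on C7), via enaminone 6 (not isolated)
Conditions: neat 5, 95 °C; then AcOH, 100 °C
Reagents that add atoms: none
Why: Enaminone formation at the acetyl group followed by acid-promoted addition–elimination of the ortho-phenol (standard chromone synthesis) closes the temporary pyranone ring onto the 6-OH.

Step 4
Reactants: 7 furochromone; 8 phenylboronic acid
Product: 9 (R)-flavanone (2,3-dihydro-7 with phenyl on pyranone C2, configuration R)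
Conditions: Pd(OCOCF3)2 (5 mol %), (S)-t-BuPyOx [(S)-4-tert-butyl-2-(pyridin-2-yl)-4,5-dihydrooxazole] (6 mol %), NH4PF6, H2O, ClCH2CH2Cl, 60 °C
Reagents that add atoms: none
Why: Palladium-catalysed asymmetric conjugate addition of an arylboronic acid to a chromone (aryl transfer to divalent palladium, face-selective carbopalladation, protonolysis of the palladium enolate); the ligand sets the phenyl-bearing center, the (S)-ligand being chosen on the expectation, by analogy with cyclic enones, that it delivers the (2R)-product (the antipode is used should the sense be opposite).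

Step 5
Reactants: 9 (R)-flavanone
Product: 10 (R)-silyl enol ether (4-trimethylsilyloxy-2H-pyran form of 9)
Conditions: Me3SiOTf, Et3N, CH2Cl2, 0 °C
Reagents that add atoms: trimethylsilyl trifluoromethanesulfonate, C[Si](C)(C)OS(=O)(=O)C(F)(F)F
Why: Soft enolisation with a silyl triflate and a tertiary amine gives the silyl enol ether without a free enolate, which would open the pyranone by E1cB and racemise C2.

Step 6
Reactants: 11 4-methylpent-3-en-1-ol
Product: 12 4-methylpent-3-enal
Conditions: Dess–Martin periodinane, CH2Cl2, 0 → 23 °C; used at once
Reagents that add atoms: none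
Why: Dess–Martin oxidation of a homoallylic primary alcohol under near-neutral conditions should give the β,γ-unsaturated aldehyde without moving the double bond into conjugation.

Step 7
Reactants: 10 (R)-silyl enol ether; 12 4-methylpent-3-enal
Product: 13 aldol (9 bearing a 1-hydroxy-4-methylpent-3-en-1-yl group on pyranone C3; C2 R; mixture at C3 and at the carbinol carbon)
Conditions: TiCl4, CH2Cl2, −78 °C; then H2O
Reagents that add atoms: none
Why: Mukaiyama aldol addition to the Lewis acid-activated aldehyde forms the C3–side chain bond without base; the two new stereocenters are erased in step 8 and C2 is not touched.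

Step 8
Reactants: 13 aldol
Product: 15 (E)-alkylidene flavanone (9 with a 4-methylpent-3-en-1-ylidene group on pyranone C3 and the alkyl chain syn to C2; C2 unchanged in space but now designated S), via mesylate 14 (not isolated)
Conditions: MeSO2Cl, Et3N, CH2Cl2, 0 → 23 °C
Reagents that add atoms: none
Why: Mesylation and E1cB elimination (aldol condensation in two stages) should give the thermodynamically preferred (E)-alkylidene, the mesylate leaving in preference to the ring aryloxide; A(1,3) strain in the (E)-isomer turns the 2-phenyl group axial, which the key step exploits.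

Step 9
Reactants: 16 1,3-dichlorobut-2-ene (E/Z mixture)
Product: 18 (3-chlorobut-2-en-1-yl)trimethylsilane, via allylmagnesium chloride 17 (not isolated)
Conditions: Mg, Me3SiCl, THF, 0 → 23 °C
Reagents that add atoms: chlorotrimethylsilane, C[Si](C)(C)Cl
Why: Barbier-type Grignard formation at the allylic C–Cl bond (the vinylic C–Cl bond is inert to magnesium under these conditions) and silylation at the unhindered CH2 terminus should give the allylsilane.

Step 10
Reactants: 18 (3-chlorobut-2-en-1-yl)trimethylsilane
Product: 20 1,3-bis(trimethylsilyl)but-2-ene (E/Z mixture), via vinyllithium 19 (not isolated)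
Conditions: Li (1% Na), Et2O, 23 °C; then Me3SiCl
Reagents that add atoms: chlorotrimethylsilane, C[Si](C)(C)Cl
Why: Reductive lithiation of the vinyl chloride and silylation gives the vinylsilane; the alkene geometry is irrelevant because this carbon becomes sp3 and then part of a ring alkene.

Step 11
Reactants: 15 (E)-alkylidene flavanone; 20 1,3-bis(trimethylsilyl)but-2-ene
Product: 24 (6-hydroxy-4-methoxy-1-benzofuran-7-yl)[(1R,2S,6R)-3-methyl-2-(3-methylbut-2-en-1-yl)-6-phenylcyclohex-3-en-1-yl]methanone (the target), via titanium enolate 21 (not isolated), via ring-opened enone 22 (not isolated), via titanium chelate 23 (not isolated)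
Conditions: TiCl4, 2,6-di-tert-butyl-4-methylpyridine, CH2Cl2, −78 → −20 °C; then H2O
Reagents that add atoms: none
Why: Proposed new method: TiCl4 activates the exocyclic enone of 15 so that the methyl- and silyl-bearing alkene carbon of 20 adds to the alkylidene carbon (Hosomi–Sakurai conjugate addition with loss of the allylic silyl group); titanium enolate 21 then expels the ring aryloxide by E1cB (flavanone-to-chalcone retro-oxa-Michael) to give the chelated enone 22, and the new α-silyl allylsilane closes the ring by a second, intramolecular anti-SE2' conjugate addition (6-endo-trig) with loss of the second silyl group, which places the double bond between C3 and C4. The closest known reaction types are the Hosomi–Sakurai conjugate allylation, the use of 1,3-bis(silyl)propenes as propene-1,3-diyl equivalents, intramolecular allylsilane–enone cyclisation and the SN2'/Michael [3+3] annulation of 2-acylallyl electrophiles with 1,3-dinucleophiles. The prenyl-bearing center C2 is set in the first addition, since A(1,3) strain with the (E)-alkylidene holds the 2-phenyl group of 15 axial and the silane attacks the opposite face; this center survives when the phenyl-bearing center is erased. C6 is then re-created under control of C2: the forming exocyclic enolate tolerates neither a 2,6-diaxial nor a 2,6-diequatorial (doubly A(1,3)-strained) arrangement, so either enone geometry and either epimer at the transient silyl-bearing carbon should converge on the 2,6-trans ring. C1 follows from axial protonation of enolate 23 anti to the pseudo-axial prenyl group, which also gives the equatorial aroyl and phenyl groups. The step needs the correct pairing of ends and 1,4- over 1,2-addition: the first is secured because only the alkylidene carbon is electrophilic until the pyranone opens and 20 can react first only at its trisubstituted carbon, the second by chelation of titanium between phenoxide and ketone and by the hindered aryl ketone.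

**Compound list**
1 | 1-(2,6-dihydroxy-4-methoxyphenyl)ethan-1-one | CC(=O)c1c(O)cc(OC)cc1O | starting material
2 | 2-bromo-1,1-diethoxyethane | CCOC(CBr)OCC | starting material
3 | 1-[2-(2,2-diethoxyethoxy)-6-hydroxy-4-methoxyphenyl]ethan-1-one | CCOC(COc1cc(OC)cc(O)c1C(C)=O)OCC | intermediate
4 | 1-(6-hydroxy-4-methoxy-1-benzofuran-7-yl)ethan-1-one | CC(=O)c1c(O)cc(OC)c2ccoc12 | intermediate
5 | N,N-dimethylformamide dimethyl acetal | COC(OC)N(C)C | starting material
6 | (E)-3-(dimethylamino)-1-(6-hydroxy-4-methoxy-1-benzofuran-7-yl)prop-2-en-1-one | CN(C)/C=C/C(=O)c1c(O)cc(OC)c2ccoc12 | intermediate (not isolated)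
7 | furochromone (4H-chromen-4-one fused across benzofuran C6–C7, methoxy retained) | O=c1ccoc2cc(OC)c3ccoc3c12 | intermediate
8 | phenylboronic acid | OB(O)c1ccccc1 | starting material
9 | (R)-flavanone (2-phenyl-2,3-dihydro-7) | O=C1C[C@H](c2ccccc2)Oc2cc(OC)c3ccoc3c12 | intermediate
10 | (R)-silyl enol ether of 9 | C[Si](C)(C)OC1=C[C@H](c2ccccc2)Oc2cc(OC)c3ccoc3c12 | intermediate
11 | 4-methylpent-3-en-1-ol | CC(C)=CCCO | starting material
12 | 4-methylpent-3-enal | CC(C)=CCC=O | intermediate
13 | aldol: 3-(1-hydroxy-4-methylpent-3-en-1-yl) derivative of 9 (C2 R; mixture at the other two centers) | O=C1C(C(O)CC=C(C)C)[C@H](c2ccccc2)Oc2cc(OC)c3ccoc3c12 | intermediate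
14 | mesylate of 13 | O=C1C(C(OS(C)(=O)=O)CC=C(C)C)[C@H](c2ccccc2)Oc2cc(OC)c3ccoc3c12 | intermediate (not isolated)
15 | (2S,3E)-3-(4-methylpent-3-en-1-ylidene) derivative of 9 | O=C1/C(=C/CC=C(C)C)[C@H](c2ccccc2)Oc2cc(OC)c3ccoc3c12 | intermediate
16 | 1,3-dichlorobut-2-ene (E/Z) | CC(Cl)=CCCl | starting material
17 | (3-chlorobut-2-en-1-yl)magnesium chloride | CC(Cl)=CC[Mg]Cl | intermediate (not isolated)
18 | (3-chlorobut-2-en-1-yl)trimethylsilane | CC(Cl)=CC[Si](C)(C)C | intermediate
19 | [4-(trimethylsilyl)but-2-en-2-yl]lithium | [Li]C(C)=CC[Si](C)(C)C | intermediate (not isolated)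
20 | 1,3-bis(trimethylsilyl)but-2-ene (E/Z) | C[Si](C)(C)CC=C(C)[Si](C)(C)C | intermediate
21 | trichlorotitanium enolate of the first conjugate adduct (pyranone intact; C3 carries the CH(prenyl)–C(Me)(SiMe3)–CH=CH2 chain; silyl-bearing carbon as a mixture) | Cl[Ti](Cl)(Cl)OC1=C([C@H](CC=C(C)C)C(C)(C=C)[Si](C)(C)C)[C@H](c2ccccc2)Oc2cc(OC)c3ccoc3c12 | intermediate (not isolated)
22 | ring-opened (E)-enone, trichlorotitanium phenoxide, with pendant α-silyl allylsilane | Cl[Ti](Cl)(Cl)Oc1cc(OC)c2ccoc2c1C(=O)/C(=C/c1ccccc1)[C@H](CC=C(C)C)C(C)(C=C)[Si](C)(C)C | intermediate (not isolated)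
23 | dichlorotitanium chelate (phenoxide and enolate oxygens) of the cyclised product | Cl[Ti]1(Cl)Oc2cc(OC)c3ccoc3c2C(O1)=C1[C@H](CC=C(C)C)C(C)=CC[C@H]1c1ccccc1 | intermediate (not isolated)
24 | (6-hydroxy-4-methoxy-1-benzofuran-7-yl)[(1R,2S,6R)-3-methyl-2-(3-methylbut-2-en-1-yl)-6-phenylcyclohex-3-en-1-yl]methanone | COc1cc(O)c(C(=O)[C@@H]2[C@H](CC=C(C)C)C(C)=CC[C@H]2c2ccccc2)c2occc12 | target

**Count and risks**
Total step count: 11. Longest linear sequence: 8 steps (1, 2, 3, 4, 5, 7, 8, 11).

Step 11 (riskiest). The cascade may stall at enolate 21 if the aryloxide is not expelled, the allylsilane may be lost by protodesilylation, the second addition may go to the carbonyl carbon, or facial control in the first addition may be incomplete. The fallback sets out from 4 and uses known chemistry that forms C1–C2 and C5–C6 instead. Claisen–Schmidt condensation of 4 with benzaldehyde (KOH, EtOH, 23 °C) would give the 2'-hydroxychalcone (E)-1-(6-hydroxy-4-methoxy-1-benzofuran-7-yl)-3-phenylprop-2-en-1-one F1. An enantioselective Diels–Alder reaction of F1 with (E)-β-ocimene follows, promoted by a chiral boron Lewis acid made from B(OPh)3 and the enantiomer of VANOL (3,3'-diphenyl-2,2'-bi-1-naphthol) that leads to the (1R,2S,6R) adduct. Boron is chelated between the ortho-hydroxyl and the ketone, and the endo transition state gives the cis aroyl/prenyl, trans aroyl/phenyl adduct. The fallback comes back to the route at 24.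

Step 4. Carbopalladation of the peri-oxygenated chromone may be slow or poorly face-selective, and arylation of the furan double bond may compete. The fallback sets out from 4. Condensation with benzaldehyde (KOH, EtOH) gives the chalcone (E)-1-(6-hydroxy-4-methoxy-1-benzofuran-7-yl)-3-phenylprop-2-en-1-one F2. Oxa-Michael cyclisation (NaOAc, EtOH, reflux) gives the racemic flavanone F3. Preparative HPLC on a cellulose tris(3,5-dimethylphenylcarbamate) phase then separates the enantiomers, and the (R)-enantiomer re-enters the route at 9.

Step 2. The liberated oxocarbenium ion or aldehyde may condense with the neighbouring acetyl group, or the electron-rich benzofuran may resinify on the acid resin. The fallback sets out from 1. O-Allylation (allyl bromide, K2CO3, acetone, reflux) gives 1-[2-(allyloxy)-6-hydroxy-4-methoxyphenyl]ethan-1-one F4. Claisen rearrangement (PhNEt2, 190 °C) moves the allyl group to the only free ortho position and gives 1-(3-allyl-2,6-dihydroxy-4-methoxyphenyl)ethan-1-one F5. Oxidative cleavage (OsO4 cat., NaIO4, THF/H2O) gives the aldehyde, which closes to the lactol 1-(2,6-dihydroxy-4-methoxy-2,3-dihydro-1-benzofuran-7-yl)ethan-1-one F6. Dehydration (H3PO4, 100 °C) comes back to the route at 4.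

Further compounds
F1 | step 11 | (E)-1-(6-hydroxy-4-methoxy-1-benzofuran-7-yl)-3-phenylprop-2-en-1-one | O=C(/C=C/c1ccccc1)c1c(O)cc(OC)c2ccoc12
F2 | step 4 | (E)-1-(6-hydroxy-4-methoxy-1-benzofuran-7-yl)-3-phenylprop-2-en-1-one | O=C(/C=C/c1ccccc1)c1c(O)cc(OC)c2ccoc12
F3 | step 4 | racemic flavanone (racemate of 9) | O=C1CC(c2ccccc2)Oc2cc(OC)c3ccoc3c12
F4 | step 2 | 1-[2-(allyloxy)-6-hydroxy-4-methoxyphenyl]ethan-1-one | CC(=O)c1c(O)cc(OC)cc1OCC=C
F5 | step 2 | 1-(3-allyl-2,6-dihydroxy-4-methoxyphenyl)ethan-1-one | CC(=O)c1c(O)cc(OC)c(CC=C)c1O
F6 | step 2 | 1-(2,6-dihydroxy-4-methoxy-2,3-dihydro-1-benzofuran-7-yl)ethan-1-one | CC(=O)c1c(O)cc(OC)c2CC(O)Oc12
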